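**Plan**

1. Retrosynthetic cuts, in order: (a) the bond from the bridge CH2 to the enol carbon of the cyclohexadienone ring, by reductive Knoevenagel coupling, with the bridge carbon carried as a formyl group on the chromene half; (b) the C2–C3 bond of the pyran ring; (c) the geranyl–C(quaternary) bond of the cyclohexadienone ring.
2. Enabling feature: in the pyran ring C2 carries O1 and two methyl groups, so it is the methine carbon of an aryl isopropyl ether at the oxocarbenium level, and C3=C4 sits on the benzene ring ortho to O1. The 2,2-dimethyl-2H-chromene is therefore a constitutional isomer of a 1-ethynyl-2-isopropoxybenzene.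
3. Forward, chromene half: symmetric 4-hydroxy-2,6-dimethoxybenzaldehyde is C-butanoylated, iodinated, O-isopropylated and alkynylated, with symmetry fixing every ring position. A gold-catalysed 1,5-hydride shift/cyclisation then closes the pyran ring and BCl3 frees the two phenols.
4. Forward, dienone half: the flat benzene ring of 3-methylphloracetophenone, blocked by chlorine at its free carbon, is dearomatised by Pd-catalysed asymmetric geranylation at the methyl-bearing carbon; zinc then removes the chlorine.
5. Union: the aldehyde of the chromene half condenses with the C–H acidic ring carbon of the dienone half and a Hantzsch ester reduces the adduct, so only the unsymmetrical CH2-bridged dimer can form.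
6. Stereochemistry: the single stereocentre comes from the chiral ligand in the dearomative allylation and is quaternary, so no later step can epimerise it; the 2E alkene comes from geraniol.

Key step: step 6

Assumption: the enolised triketones are drawn in one tautomer (that of the target SMILES), and the ligand enantiomer in step 10 is the one that gives the configuration shown.

**Route**

Step 1
Reactants: 1 4-hydroxy-2,6-dimethoxybenzaldehyde
Product: 2 3-butanoyl-4-hydroxy-2,6-dimethoxybenzaldehyde
Conditions: butanoic acid (3 equiv), BF3·OEt2 (3 equiv), 80 °C; then aq. NaOAc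
Reagents that add atoms: butanoic acid, CCCC(=O)O
Why: Friedel–Crafts (Nencki-type) C-acylation at one of the two symmetry-equivalent carbons that lie ortho to the free hydroxyl, ortho to one methoxy and para to the other and only meta to the formyl group, so a single mono-ketone should form and the hydrogen-bonded ortho-hydroxy ketone resists a second acylation.

Step 2
Reactants: 2 3-butanoyl-4-hydroxy-2,6-dimethoxybenzaldehyde
Product: 3 3-butanoyl-4-hydroxy-5-iodo-2,6-dimethoxybenzaldehyde
Conditions: NIS (1.05 equiv), TFA (10 mol%), MeCN, 0 °C to rt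
Reagents that add atoms: N-iodosuccinimide, O=C1CCC(=O)N1I
Why: Electrophilic aromatic iodination at the only remaining ring C–H, which is ortho to the phenol, so the position of the future alkyne is fixed without any regiochemical choice.

Step 3
Reactants: 3 3-butanoyl-4-hydroxy-5-iodo-2,6-dimethoxybenzaldehyde
Product: 4 3-butanoyl-5-iodo-2,6-dimethoxy-4-(propan-2-yloxy)benzaldehyde
Conditions: 2-iodopropane (3 equiv), K2CO3, DMF, 60 °C
Reagents that add atoms: 2-iodopropane, CC(C)I
Why: Williamson etherification of the acidic phenol (para to formyl, ortho to acyl), which installs the isopropyl ether whose methine carbon and two methyl groups later become C2 and its gem-dimethyl pair.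

Step 4
Reactants: 4 3-butanoyl-5-iodo-2,6-dimethoxy-4-(propan-2-yloxy)benzaldehyde
Product: 5 3-butanoyl-2,6-dimethoxy-4-(propan-2-yloxy)-5-[(trimethylsilyl)ethynyl]benzaldehyde
Conditions: ethynyltrimethylsilane (1.5 equiv), PdCl2(PPh3)2 (5 mol%), CuI (10 mol%), Et3N, THF, 60 °C
Reagents that add atoms: ethynyltrimethylsilane, C#C[Si](C)(C)C
Why: Sonogashira coupling of an aryl iodide whose oxidative addition is helped by the two carbonyl groups meta to it, while the aldehyde, ketone and ethers are inert to the conditions.

Step 5
Reactants: 5 3-butanoyl-2,6-dimethoxy-4-(propan-2-yloxy)-5-[(trimethylsilyl)ethynyl]benzaldehyde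
Product: 6 3-butanoyl-5-ethynyl-2,6-dimethoxy-4-(propan-2-yloxy)benzaldehyde
Conditions: K2CO3 (0.2 equiv), MeOH, 0 °C to rt
Reagents that add atoms: none
Why: Base-catalysed methanolysis (protodesilylation) of the alkynyl–silicon bond, which is mild enough to leave the aldehyde, the ketone and the ethers unchanged.

Step 6
Reactants: 6 3-butanoyl-5-ethynyl-2,6-dimethoxy-4-(propan-2-yloxy)benzaldehyde
Product: 7 8-butanoyl-5,7-dimethoxy-2,2-dimethyl-2H-chromene-6-carbaldehyde
Conditions: (XPhos)Au(NCMe)SbF6 (5 mol%), 4 Å MS, ClCH2CH2Cl, 80 °C
Reagents that add atoms: none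
Why: Proposed new method: the cationic monovalent gold centre π-binds the terminal alkyne of 6 and polarises it in the Markovnikov sense, so that the ring-bound alkyne carbon (future C4), ortho to the isopropoxy and one methoxy oxygen and para to the other, becomes electrophilic and accepts the methine hydrogen of the adjacent isopropyl ether as hydride through a six-membered transition state (1,5-hydride shift), leaving a 2-aryloxyprop-2-ylium oxocarbenium ion (future C2) beside a (Z)-styrylgold unit (future C3). The vinylgold carbon then attacks the oxocarbenium carbon, which forms the C2–C3 bond, closes the pyran ring and releases the gold cation, so the net change is an isomerisation with no atoms added or lost. The closest known reaction type is the gold- or platinum-catalysed 1,5-hydride shift/cyclisation (internal redox hydroalkylation) of alkynes carrying an α-oxy or α-amino C–H donor, known for dialkyl ethers and tertiary amines; an aryl isopropyl ether donating to an ortho ethynyl group to give a 2H-chromene is the untested extension. The one ring closes in a 6-endo-trig mode with respect to the C=O+ bond of the oxocarbenium ion (Prins-type attack of a vinyl metal), and no five-membered alternative exists because the only nucleophilic carbon is the gold-bearing terminal one. No stereocentre is formed, since C2 carries two methyl groups. The step needs donor selectivity and chemoselectivity: the tertiary isopropyl C–H should be chosen over the O-methyl groups because only it gives a dialkyl-substituted oxocarbenium ion, the Markovnikov polarisation set by the three ring oxygens disfavours the anti-Markovnikov 5-endo attack of an ether oxygen that would lead to a benzofuran, and the aldehyde and ketone are meta to the alkyne and cannot reach it.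

Step 7
Reactants: 7 8-butanoyl-5,7-dimethoxy-2,2-dimethyl-2H-chromene-6-carbaldehyde
Product: 8 8-butanoyl-5,7-dihydroxy-2,2-dimethyl-2H-chromene-6-carbaldehyde
Conditions: BCl3 (3 equiv), CH2Cl2, −78 to 0 °C; then MeOH, aq. NaHCO3
Reagents that add atoms: none
Why: Chelation-controlled Lewis-acid O-demethylation, in which each carbonyl group directs cleavage of one neighbouring methyl ether through a six-membered boron chelate (O7 between formyl and butanoyl, O5 next to formyl), while the tertiary-alkyl ring ether and the styrene-type alkene should survive at low temperature because the butanoyl oxygen is tied up with O7.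

Step 8
Reactants: 9 1-(2,4,6-trihydroxy-3-methylphenyl)ethan-1-one
Product: 10 1-(3-chloro-2,4,6-trihydroxy-5-methylphenyl)ethan-1-one
Conditions: NCS (1.0 equiv), MeCN, 0 °C
Reagents that add atoms: N-chlorosuccinimide, O=C1CCC(=O)N1Cl
Why: Electrophilic aromatic chlorination at the single unsubstituted ring carbon, which installs a removable blocking group so that step 10 cannot C-geranylate that position with rearomatisation.

Step 9
Reactants: 11 geraniol, (2E)-3,7-dimethylocta-2,6-dien-1-ol
Product: 12 geranyl methyl carbonate, (2E)-3,7-dimethylocta-2,6-dien-1-yl methyl carbonate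
Conditions: ClCO2Me (1.2 equiv), pyridine, CH2Cl2, 0 °C
Reagents that add atoms: methyl chloroformate, COC(=O)Cl
Why: O-acylation of the primary allylic alcohol to the carbonate, which ionises readily on palladium and releases its own base, with the 2E alkene untouched.

Step 10
Reactants: 10 1-(3-chloro-2,4,6-trihydroxy-5-methylphenyl)ethan-1-one; 12 geranyl methyl carbonate
Product: 13 (4S)-2-acetyl-6-chloro-4-[(2E)-3,7-dimethylocta-2,6-dien-1-yl]-3,5-dihydroxy-4-methylcyclohexa-2,5-dien-1-one
Conditions: Pd2(dba)3·CHCl3 (2.5 mol%), DACH-phenyl Trost ligand (7.5 mol%, the enantiomer that gives the drawn configuration), THF, 0 °C to rt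
Reagents that add atoms: none
Why: Tsuji–Trost asymmetric allylic alkylation run as a dearomatisation, in which the π-geranyl complex formed from zerovalent palladium is attacked at its primary terminus by the methyl-bearing ring carbon of the phenolate (the acetyl-bearing carbon is unreactive and the chlorine-bearing one is deactivated), so that the benzene ring becomes the cyclohexadienone and the quaternary stereocentre is set by the chiral ligand pocket, which should tell the two faces of the planar phenolate apart through its unlike flanks (hydrogen-bonded acetyl side against chlorine side).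

Step 11
Reactants: 13 (4S)-2-acetyl-6-chloro-4-[(2E)-3,7-dimethylocta-2,6-dien-1-yl]-3,5-dihydroxy-4-methylcyclohexa-2,5-dien-1-one
Product: 14 (4R)-2-acetyl-4-[(2E)-3,7-dimethylocta-2,6-dien-1-yl]-3,5-dihydroxy-4-methylcyclohexa-2,5-dien-1-one
Conditions: Zn dust, AcOH, THF, 0 °C to rt
Reagents that add atoms: none
Why: Zinc reduction of an α-chloro-β-dicarbonyl unit to the zinc enolate, protonated by acetic acid, which leaves the isolated alkenes and the quaternary centre untouched (the descriptor changes from S to R only because chlorine no longer ranks its flank higher).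

Step 12
Reactants: 8 8-butanoyl-5,7-dihydroxy-2,2-dimethyl-2H-chromene-6-carbaldehyde; 14 (4R)-2-acetyl-4-[(2E)-3,7-dimethylocta-2,6-dien-1-yl]-3,5-dihydroxy-4-methylcyclohexa-2,5-dien-1-one
Product: 16 (4R)-2-acetyl-6-[(8-butanoyl-5,7-dihydroxy-2,2-dimethyl-2H-chromen-6-yl)methyl]-4-[(2E)-3,7-dimethylocta-2,6-dien-1-yl]-3,5-dihydroxy-4-methylcyclohexa-2,5-dien-1-one, via Knoevenagel adduct 15 (not isolated)
Conditions: L-proline (20 mol%), diethyl 2,6-dimethyl-1,4-dihydropyridine-3,5-dicarboxylate (1.2 equiv), CH2Cl2/EtOH, rt
Reagents that add atoms: none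
Why: Organocatalytic three-component reductive alkylation, in which amine-catalysed Knoevenagel condensation of the C–H acidic ring carbon of 14 with the aldehyde gives the quinone-methide-like alkylidene 15 and its electron-poor exocyclic alkene takes hydride from the Hantzsch ester, so the formyl carbon becomes the bridge CH2, no stereocentre is created and the chromene and geranyl alkenes are not reduced.

**Compound list**

1 | 4-hydroxy-2,6-dimethoxybenzaldehyde | O=Cc1c(OC)cc(O)cc1OC | starting material
2 | 3-butanoyl-4-hydroxy-2,6-dimethoxybenzaldehyde | O=Cc1c(OC)c(C(=O)CCC)c(O)cc1OC | intermediate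
3 | 3-butanoyl-4-hydroxy-5-iodo-2,6-dimethoxybenzaldehyde | O=Cc1c(OC)c(C(=O)CCC)c(O)c(I)c1OC | intermediate
4 | 3-butanoyl-5-iodo-2,6-dimethoxy-4-(propan-2-yloxy)benzaldehyde | O=Cc1c(OC)c(C(=O)CCC)c(OC(C)C)c(I)c1OC | intermediate
5 | 3-butanoyl-2,6-dimethoxy-4-(propan-2-yloxy)-5-[(trimethylsilyl)ethynyl]benzaldehyde | O=Cc1c(OC)c(C(=O)CCC)c(OC(C)C)c(C#C[Si](C)(C)C)c1OC | intermediate
6 | 3-butanoyl-5-ethynyl-2,6-dimethoxy-4-(propan-2-yloxy)benzaldehyde | O=Cc1c(OC)c(C(=O)CCC)c(OC(C)C)c(C#C)c1OC | intermediate
7 | 8-butanoyl-5,7-dimethoxy-2,2-dimethyl-2H-chromene-6-carbaldehyde | CCCC(=O)c1c(OC)c(C=O)c(OC)c2c1OC(C)(C)C=C2 | intermediate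
8 | 8-butanoyl-5,7-dihydroxy-2,2-dimethyl-2H-chromene-6-carbaldehyde | CCCC(=O)c1c(O)c(C=O)c(O)c2c1OC(C)(C)C=C2 | intermediate
9 | 1-(2,4,6-trihydroxy-3-methylphenyl)ethan-1-one | CC(=O)c1c(O)cc(O)c(C)c1O | starting material
10 | 1-(3-chloro-2,4,6-trihydroxy-5-methylphenyl)ethan-1-one | CC(=O)c1c(O)c(Cl)c(O)c(C)c1O | intermediate
11 | geraniol, (2E)-3,7-dimethylocta-2,6-dien-1-ol | OC/C=C(\C)CCC=C(C)C | starting material
12 | geranyl methyl carbonate, (2E)-3,7-dimethylocta-2,6-dien-1-yl methyl carbonate | COC(=O)OC/C=C(\C)CCC=C(C)C | intermediate
13 | (4S)-2-acetyl-6-chloro-4-[(2E)-3,7-dimethylocta-2,6-dien-1-yl]-3,5-dihydroxy-4-methylcyclohexa-2,5-dien-1-one (same spatial arrangement as 14) | ClC1=C(O)[C@@](C)(C/C=C(\C)CCC=C(C)C)C(O)=C(C(C)=O)C1=O | intermediate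
14 | (4R)-2-acetyl-4-[(2E)-3,7-dimethylocta-2,6-dien-1-yl]-3,5-dihydroxy-4-methylcyclohexa-2,5-dien-1-one | C1=C(O)[C@@](C)(C/C=C(\C)CCC=C(C)C)C(O)=C(C(C)=O)C1=O | intermediate
15 | Knoevenagel adduct, (4S)-2-acetyl-6-[(8-butanoyl-5,7-dihydroxy-2,2-dimethyl-2H-chromen-6-yl)methylidene]-4-[(2E)-3,7-dimethylocta-2,6-dien-1-yl]-3-hydroxy-4-methylcyclohex-2-ene-1,5-dione (same spatial arrangement as 14; geometry of the exocyclic alkene not defined) | CCCC(=O)c1c(O)c(C=C2C(=O)[C@@](C)(C/C=C(\C)CCC=C(C)C)C(O)=C(C(C)=O)C2=O)c(O)c2c1OC(C)(C)C=C2 | intermediate (not isolated)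
16 | CNP0152509.1, (4R)-2-acetyl-6-[(8-butanoyl-5,7-dihydroxy-2,2-dimethyl-2H-chromen-6-yl)methyl]-4-[(2E)-3,7-dimethylocta-2,6-dien-1-yl]-3,5-dihydroxy-4-methylcyclohexa-2,5-dien-1-one | CCCC(=O)c1c(O)c(CC2=C(O)[C@@](C)(C/C=C(\C)CCC=C(C)C)C(O)=C(C(C)=O)C2=O)c(O)c2c1OC(C)(C)C=C2 | target

**Step count and risks**

Total step count: 12. Longest linear sequence: 8 steps (steps 1 to 7, then step 12).

Steps most likely to fail:

1. Step 6. The hydride transfer from an aryl isopropyl ether whose oxygen is conjugated to two carbonyl groups may be too slow, so that the catalyst is lost as a gold acetylide, or an ether oxygen may add to the alkyne with loss of the alkyl group. The fallback sets out from 2 and comes back at 7. Compound 2 would be alkylated with 3-chloro-3-methylbut-1-yne (K2CO3, KI, CuI cat., acetone, 60 °C) to give 3-butanoyl-2,6-dimethoxy-4-[(2-methylbut-3-yn-2-yl)oxy]benzaldehyde F1. Heating F1 in xylene at 140 °C should then bring about the aromatic propargyl Claisen rearrangement, 1,5-hydrogen shift and oxa-6π electrocyclisation at the only free ortho carbon, which gives 7. Steps 7 and 12 follow unchanged.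

2. Step 10. Facial discrimination of a nearly symmetric phenolate may be poor, and allylation at oxygen or at the chlorine-bearing carbon, or syn/anti exchange of the π-geranyl unit with loss of the E geometry, may compete. The fallback sets out from 10 and comes back at 14. Compound 10 would be alkylated without a chiral catalyst (geranyl bromide, NaOMe, MeOH, 0 °C) to give racemic 2-acetyl-6-chloro-4-[(2E)-3,7-dimethylocta-2,6-dien-1-yl]-3,5-dihydroxy-4-methylcyclohexa-2,5-dien-1-one F2. Dechlorination as in step 11 (Zn, AcOH, THF) would give racemic 2-acetyl-4-[(2E)-3,7-dimethylocta-2,6-dien-1-yl]-3,5-dihydroxy-4-methylcyclohexa-2,5-dien-1-one F3, and the enantiomers would be separated by preparative chromatography on a chiral stationary phase; the R enantiomer is 14.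

3. Step 12. The doubly hydrogen-bonded aldehyde may condense sluggishly, or the alkylidene intermediate may cyclise through a phenol or enol oxygen before hydride is delivered. The fallback sets out from 8 and comes back at 16. Reductive amination of 8 (Me2NH, NaBH(OAc)3, ClCH2CH2Cl, rt) would give the Mannich base 1-{6-[(dimethylamino)methyl]-5,7-dihydroxy-2,2-dimethyl-2H-chromen-8-yl}butan-1-one F4. Heating F4 with 14 in dioxane at 90 °C should expel dimethylamine to form the ortho-quinone methide, which is trapped by the C–H acidic carbon of 14 in a Michael addition to give 16.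

**Further compounds**

F1 | step 6 | 3-butanoyl-2,6-dimethoxy-4-[(2-methylbut-3-yn-2-yl)oxy]benzaldehyde | O=Cc1c(OC)c(C(=O)CCC)c(OC(C)(C)C#C)cc1OC
F2 | step 10 | racemic 2-acetyl-6-chloro-4-[(2E)-3,7-dimethylocta-2,6-dien-1-yl]-3,5-dihydroxy-4-methylcyclohexa-2,5-dien-1-one | ClC1=C(O)C(C)(C/C=C(\C)CCC=C(C)C)C(O)=C(C(C)=O)C1=O
F3 | step 10 | racemic 2-acetyl-4-[(2E)-3,7-dimethylocta-2,6-dien-1-yl]-3,5-dihydroxy-4-methylcyclohexa-2,5-dien-1-one | C1=C(O)C(C)(C/C=C(\C)CCC=C(C)C)C(O)=C(C(C)=O)C1=O
F4 | step 12 | 1-{6-[(dimethylamino)methyl]-5,7-dihydroxy-2,2-dimethyl-2H-chromen-8-yl}butan-1-one | CCCC(=O)c1c(O)c(CN(C)C)c(O)c2c1OC(C)(C)C=C2
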